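**Retrosynthetic overview**

1. The target 18 comes from 17 by hydrogenolysis of two benzyl ethers. 17 comes from the acyclic 3,5,7-triketo ester 16 by Claisen (Dieckmann) closure of the bond between carbons 2 and 3 of ring A, with the CH2 bridge and ring B already attached at carbon 6.
2. The feature that carries the strategy is ring A, numbered as in the name of 17: carbon 1 (ring C=O), carbon 2 (butanoyl-bearing carbon), carbon 3 (enol carbon), carbon 4 (CMe2), carbon 5 (enol carbon), carbon 6 (bridge-bearing carbon). It is the folded tautomer of a 3,5,7-triketo ester whose non-enolisable quaternary carbon 4 lies alpha to the ester carbon, which becomes carbon 3.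
3. 16 comes from isoxazole 14, in which the isoxazole masks the 1,3-diketone made up of the carbon 1 carbonyl and the butanoyl carbonyl. 14 comes from C-benzylation of the isoxazolyl keto ester 6 with the benzylic bromide 13 of ring B.
4. 6 comes from 5-methyl-3-propylisoxazole 4 (nitrile oxide cycloaddition of 1 with 2) and diester 5. 13 comes from 2,5-dimethylresorcinol 7 by acylation, formylation, benzylation, reduction and bromination.
5. Ring order: ring B is carried from 7; the temporary isoxazole ring is made in step 1 and opened in step 9; ring A is closed last, in step 10.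

Key step: step 10

**Remarks on the chemistry**

- The phenols of ring B are carried as benzyl ethers. These survive the dilute aqueous acid that unmasks the triketone and are removed at the end under neutral conditions.
- Compounds 16, 17 and 18 are drawn as single enol tautomers of equilibrating mixtures. The carbon between the isoxazole (or enaminone) and the ketone in 14 and 15 is racemic and becomes trigonal in ring A.
- Lithio and sodio derivatives formed by simple deprotonation are treated as salts of the numbered compounds and are not numbered separately.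

**Route**

Step 1
Reactants: 1 1-nitrobutane; 2 propyne
Product: 4 5-methyl-3-propyl-1,2-oxazole, via butanenitrile oxide 3 (not isolated)
Conditions: PhNCO (2.1 equiv), Et3N (cat.), propyne (excess, condensed), toluene, sealed tube, rt to 50 °C
Reagents that add atoms: none
Why: Mukaiyama–Hoshino dehydration of the primary nitroalkane releases the nitrile oxide slowly in the presence of excess alkyne, and the Huisgen 1,3-dipolar cycloaddition with a terminal alkyne places the alkyne substituent at position 5 of the isoxazole, which fixes the 3-propyl-5-methyl pattern.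

Step 2
Reactants: 4 5-methyl-3-propyl-1,2-oxazole (2.1 equiv); 5 dimethyl 2,2-dimethylmalonate (1.0 equiv)
Product: 6 methyl 2,2-dimethyl-3-oxo-4-(3-propyl-1,2-oxazol-5-yl)butanoate
Conditions: LDA (2.1 equiv), THF, −78 °C; then 5, −78 to −20 °C; aq. NH4Cl
Reagents that add atoms: none
Why: Lateral lithiation of a 3,5-dialkylisoxazole takes place at the methyl group on position 5, and the Claisen-type acylation by the non-enolisable diester should stop after one ester has reacted because the keto ester formed is at once deprotonated by the second equivalent of the lithio species to an unreactive enolate.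

Step 3
Reactants: 7 2,5-dimethylresorcinol; 8 butyryl chloride
Product: 9 1-(2,4-dihydroxy-3,6-dimethylphenyl)butan-1-one
Conditions: AlCl3 (3 equiv), CH2Cl2/PhNO2, 0 °C to rt; aq. HCl
Reagents that add atoms: none
Why: Friedel–Crafts acylation, in which the two free ring positions of 7 are equivalent by symmetry, each lies ortho to one hydroxyl and para to the other, and the acyl group introduced deactivates the ring against a second acylation.

Step 4
Reactants: 9 1-(2,4-dihydroxy-3,6-dimethylphenyl)butan-1-one
Product: 10 3-butanoyl-4,6-dihydroxy-2,5-dimethylbenzaldehyde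
Conditions: Cl2CHOMe (1.5 equiv), TiCl4 (3 equiv), CH2Cl2, 0 °C to rt; then 1 M aq. HCl
Reagents that add atoms: dichloromethyl methyl ether, COC(Cl)Cl (formyl carbon); water, O (formyl oxygen on hydrolysis)
Why: Rieche formylation, for which the single free ring position is still activated by one ortho and one para hydroxyl and which tolerates two flanking substituents, as in the formylation of mesitylene.

Step 5
Reactants: 10 3-butanoyl-4,6-dihydroxy-2,5-dimethylbenzaldehyde
Product: 11 4,6-bis(benzyloxy)-3-butanoyl-2,5-dimethylbenzaldehyde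
Conditions: BnBr (2.5 equiv), K2CO3 (3 equiv), DMF, 60 °C
Reagents that add atoms: benzyl bromide, BrCc1ccccc1
Why: Williamson etherification, run warm in DMF because both phenols are hydrogen-bonded to an ortho carbonyl, with ring C-alkylation closed off because every ring carbon is substituted.

Step 6
Reactants: 11 4,6-bis(benzyloxy)-3-butanoyl-2,5-dimethylbenzaldehyde
Product: 12 [4,6-bis(benzyloxy)-3-butanoyl-2,5-dimethylphenyl]methanol
Conditions: NaBH4 (0.5 equiv), THF/MeOH, −20 to 0 °C
Reagents that add atoms: none
Why: Chemoselective borohydride reduction, in which the aldehyde is far more electrophilic than the aryl ketone, which is shielded by two ortho substituents and twisted out of conjugation.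

Step 7
Reactants: 12 [4,6-bis(benzyloxy)-3-butanoyl-2,5-dimethylphenyl]methanol
Product: 13 1-[2,4-bis(benzyloxy)-5-(bromomethyl)-3,6-dimethylphenyl]butan-1-one
Conditions: CBr4 (1.3 equiv), PPh3 (1.3 equiv), CH2Cl2, 0 °C; used at once
Reagents that add atoms: carbon tetrabromide, BrC(Br)(Br)Br
Why: The Appel reaction converts the benzylic alcohol into the bromide under neutral conditions that leave the benzyl ethers and the ketone alone, and the electron-rich bromide is taken forward without storage.

Step 8
Reactants: 6 methyl 2,2-dimethyl-3-oxo-4-(3-propyl-1,2-oxazol-5-yl)butanoate; 13 1-[2,4-bis(benzyloxy)-5-(bromomethyl)-3,6-dimethylphenyl]butan-1-one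
Product: 14 methyl 5-[4,6-bis(benzyloxy)-3-butanoyl-2,5-dimethylphenyl]-2,2-dimethyl-3-oxo-4-(3-propyl-1,2-oxazol-5-yl)pentanoate (racemic)
Conditions: 6, NaH (1.05 equiv), THF/DMF 4:1, 0 °C; then 13, 0 °C to rt
Reagents that add atoms: none
Why: Enolate C-alkylation by bimolecular nucleophilic substitution, in which the methylene between the isoxazole and the ketone is by far the most acidic C–H of either partner, its sodium enolate should react at carbon with a benzylic bromide, the tertiary centre formed is too hindered for a second alkylation, and the new stereocentre is racemic and is lost when ring A is formed.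

Step 9
Reactants: 14 methyl 5-[4,6-bis(benzyloxy)-3-butanoyl-2,5-dimethylphenyl]-2,2-dimethyl-3-oxo-4-(3-propyl-1,2-oxazol-5-yl)pentanoate
Product: 16 methyl (4Z)-4-{[4,6-bis(benzyloxy)-3-butanoyl-2,5-dimethylphenyl]methyl}-5-hydroxy-2,2-dimethyl-3,7-dioxodec-4-enoate (enol form of the 3,5,7-triketo ester), via enaminone 15 (not isolated)
Conditions: H2 (1 atm), Raney Ni, EtOH/THF, rt; filter; then 1 M aq. HCl, THF, 0 °C to rt
Reagents that add atoms: water, O
Why: Hydrogenolytic N–O cleavage of the isoxazole, used here as a masked 1,3-diketone, gives the vinylogous amide under neutral room-temperature conditions that spare aryl benzyl ethers and the hindered ketones, and dilute acid then hydrolyses it to the ketone, while condensation of the nitrogen onto the ketone that becomes carbon 5 of ring A is slowed by the quaternary carbon and the benzylated carbon that flank that ketone.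

Step 10
Reactants: 16 methyl (4Z)-4-{[4,6-bis(benzyloxy)-3-butanoyl-2,5-dimethylphenyl]methyl}-5-hydroxy-2,2-dimethyl-3,7-dioxodec-4-enoate
Product: 17 6-{[4,6-bis(benzyloxy)-3-butanoyl-2,5-dimethylphenyl]methyl}-2-butanoyl-3,5-dihydroxy-4,4-dimethylcyclohexa-2,5-dien-1-one
Conditions: NaOMe (4 equiv), MeOH, 0 °C to 50 °C; then cold 1 M aq. HCl to pH 2
Reagents that add atoms: none
Why: Methoxide converts 16 into its enolates, and the carbon that becomes carbon 2 of ring A, the central carbon of the 1,3-diketone made up of the future carbon 1 ketone and the butanoyl ketone, adds to the ester carbonyl that becomes carbon 3, after which loss of methoxide leaves the new bond between carbons 2 and 3. The closest known reaction type is the Claisen (Dieckmann) cyclisation of 3,5,7-triketo esters to 2-acylcyclohexane-1,3,5-triones, the laboratory counterpart of acylphloroglucinol biosynthesis. Ring A closes in a 6-exo-trig mode at the ester carbonyl, which is allowed, helped by the gem-dimethyl group at carbon 4, which cannot enolise and so keeps the ester electrophilic while favouring the folded conformer. No stereocentre is formed or carried through. The step needs C-acylation at carbon 2 to win over lactonisation through an enol oxygen, aldol closure from the butanoyl alpha-methylene onto the carbon 5 ketone, and methoxide cleavage of the diketone; the higher acidity of carbon 2, the hindrance around the carbon 5 ketone and the reversibility of O-acylation under methoxide should secure this, because only the C-acylated product is drained as its doubly stabilised triketone enolate.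

Step 11
Reactants: 17 6-{[4,6-bis(benzyloxy)-3-butanoyl-2,5-dimethylphenyl]methyl}-2-butanoyl-3,5-dihydroxy-4,4-dimethylcyclohexa-2,5-dien-1-one
Product: 18 2-butanoyl-6-[(3-butanoyl-4,6-dihydroxy-2,5-dimethylphenyl)methyl]-3,5-dihydroxy-4,4-dimethylcyclohexa-2,5-dien-1-one (CNP0295128.0)
Conditions: H2 (1 atm), 10% Pd/C, EtOAc, rt
Reagents that add atoms: none
Why: Catalytic hydrogenolysis of the two aryl benzyl ethers under neutral conditions, at which the enolised triketone, the aryl ketone and the methylene bridge should not be reduced.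

**Compound list**

1 | 1-nitrobutane | CCCC[N+](=O)[O-] | starting material
2 | propyne | CC#C | starting material
3 | butanenitrile oxide | CCCC#[N+][O-] | intermediate
4 | 5-methyl-3-propyl-1,2-oxazole | CCCc1cc(C)on1 | intermediate
5 | dimethyl 2,2-dimethylmalonate | COC(=O)C(C)(C)C(=O)OC | starting material
6 | methyl 2,2-dimethyl-3-oxo-4-(3-propyl-1,2-oxazol-5-yl)butanoate | CCCc1cc(CC(=O)C(C)(C)C(=O)OC)on1 | intermediate
7 | 2,5-dimethylresorcinol | Cc1cc(O)c(C)c(O)c1 | starting material
8 | butyryl chloride | CCCC(=O)Cl | starting material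
9 | 1-(2,4-dihydroxy-3,6-dimethylphenyl)butan-1-one | CCCC(=O)c1c(C)cc(O)c(C)c1O | intermediate
10 | 3-butanoyl-4,6-dihydroxy-2,5-dimethylbenzaldehyde | CCCC(=O)c1c(C)c(C=O)c(O)c(C)c1O | intermediate
11 | 4,6-bis(benzyloxy)-3-butanoyl-2,5-dimethylbenzaldehyde | CCCC(=O)c1c(C)c(C=O)c(OCc2ccccc2)c(C)c1OCc1ccccc1 | intermediate
12 | [4,6-bis(benzyloxy)-3-butanoyl-2,5-dimethylphenyl]methanol | CCCC(=O)c1c(C)c(CO)c(OCc2ccccc2)c(C)c1OCc1ccccc1 | intermediate
13 | 1-[2,4-bis(benzyloxy)-5-(bromomethyl)-3,6-dimethylphenyl]butan-1-one | CCCC(=O)c1c(C)c(CBr)c(OCc2ccccc2)c(C)c1OCc1ccccc1 | intermediate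
14 | methyl 5-[4,6-bis(benzyloxy)-3-butanoyl-2,5-dimethylphenyl]-2,2-dimethyl-3-oxo-4-(3-propyl-1,2-oxazol-5-yl)pentanoate (racemic) | CCCc1cc(C(Cc2c(C)c(C(=O)CCC)c(OCc3ccccc3)c(C)c2OCc2ccccc2)C(=O)C(C)(C)C(=O)OC)on1 | intermediate
15 | methyl (6Z)-7-amino-4-{[4,6-bis(benzyloxy)-3-butanoyl-2,5-dimethylphenyl]methyl}-2,2-dimethyl-3,5-dioxodec-6-enoate (racemic) | CCC/C(N)=C/C(=O)C(Cc1c(C)c(C(=O)CCC)c(OCc2ccccc2)c(C)c1OCc1ccccc1)C(=O)C(C)(C)C(=O)OC | intermediate
16 | methyl (4Z)-4-{[4,6-bis(benzyloxy)-3-butanoyl-2,5-dimethylphenyl]methyl}-5-hydroxy-2,2-dimethyl-3,7-dioxodec-4-enoate | COC(=O)C(C)(C)C(=O)/C(Cc1c(C)c(C(=O)CCC)c(OCc2ccccc2)c(C)c1OCc1ccccc1)=C(\O)CC(=O)CCC | intermediate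
17 | 6-{[4,6-bis(benzyloxy)-3-butanoyl-2,5-dimethylphenyl]methyl}-2-butanoyl-3,5-dihydroxy-4,4-dimethylcyclohexa-2,5-dien-1-one | CCCC(=O)C1=C(O)C(C)(C)C(O)=C(Cc2c(C)c(C(=O)CCC)c(OCc3ccccc3)c(C)c2OCc2ccccc2)C1=O | intermediate
18 | 2-butanoyl-6-[(3-butanoyl-4,6-dihydroxy-2,5-dimethylphenyl)methyl]-3,5-dihydroxy-4,4-dimethylcyclohexa-2,5-dien-1-one | CCCC(=O)C1=C(O)C(C)(C)C(O)=C(Cc2c(C)c(C(=O)CCC)c(O)c(C)c2O)C1=O | target

**Step count**

Total steps: 11. Longest linear sequence: 9 steps (steps 3 to 11, from 7 to 18).

**Steps most likely to fail**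

Step 10. The ring closure may be diverted by O-acylation to a lactone, by methoxide cleavage of the 2-substituted 1,3-diketone, or stalled by slow attack at the neopentyl-type ester. The fallback brings ring A in already closed. It sets out from bromide 13 and from commercial 1-(2,4,6-trihydroxyphenyl)butan-1-one F1. F1 is geminally C-methylated (MeI, NaOMe, MeOH) to 2-butanoyl-3,5-dihydroxy-4,4-dimethylcyclohexa-2,5-dien-1-one F2. The enolate of F2 (NaOMe, MeOH, 0 °C to rt) is then C-alkylated at its free ring carbon with 13, and the route is rejoined at 17.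

Step 9. After N–O cleavage the enaminone nitrogen may condense onto the ketone beside the quaternary carbon to give a 4-pyridone, or the freed triketone may cyclodehydrate to a 4-pyranone under the acid. The fallback uses an oxygen-only mask for the terminal ketone and sets out from bromide 13. Commercial ethyl 3-oxohexanoate F3 is ketalised (ethylene glycol, p-TsOH, toluene, Dean–Stark) to ethyl 2-(2-propyl-1,3-dioxolan-2-yl)acetate F4. The lithium enolate of commercial methyl 2,2-dimethyl-3-oxobutanoate F5 (2 equiv, LDA, THF, −78 to 0 °C) then undergoes crossed Claisen condensation with F4 to give methyl 2,2-dimethyl-3,5-dioxo-6-(2-propyl-1,3-dioxolan-2-yl)hexanoate F6. F6 is C-benzylated at the central diketone carbon with 13 (K2CO3, acetone, rt) to give methyl 4-{[4,6-bis(benzyloxy)-3-butanoyl-2,5-dimethylphenyl]methyl}-2,2-dimethyl-3,5-dioxo-6-(2-propyl-1,3-dioxolan-2-yl)hexanoate F7. Ketal hydrolysis (1 M aq. HCl, THF, rt) then delivers 16, where the route is rejoined.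

Step 8. The hindered enolate may react at oxygen, or the electron-rich benzylic bromide may ionise and self-condense before it is captured. The fallback replaces the alkylation by condensation and reduction, and sets out from 6 and aldehyde 11. Knoevenagel condensation (TiCl4, pyridine, THF, 0 °C to rt) gives methyl 5-[4,6-bis(benzyloxy)-3-butanoyl-2,5-dimethylphenyl]-2,2-dimethyl-3-oxo-4-(3-propyl-1,2-oxazol-5-yl)pent-4-enoate F8 as an E/Z mixture. Conjugate reduction of this doubly activated alkene with Hantzsch ester (SiO2, toluene, 80 °C) returns to the route at 14.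

**Further compounds**

F1 | step 10 | 1-(2,4,6-trihydroxyphenyl)butan-1-one (commercial) | CCCC(=O)c1c(O)cc(O)cc1O
F2 | step 10 | 2-butanoyl-3,5-dihydroxy-4,4-dimethylcyclohexa-2,5-dien-1-one | CCCC(=O)C1=C(O)C(C)(C)C(O)=CC1=O
F3 | step 9 | ethyl 3-oxohexanoate (commercial) | CCCC(=O)CC(=O)OCC
F4 | step 9 | ethyl 2-(2-propyl-1,3-dioxolan-2-yl)acetate | CCCC1(CC(=O)OCC)OCCO1
F5 | step 9 | methyl 2,2-dimethyl-3-oxobutanoate (commercial) | CC(=O)C(C)(C)C(=O)OC
F6 | step 9 | methyl 2,2-dimethyl-3,5-dioxo-6-(2-propyl-1,3-dioxolan-2-yl)hexanoate | CCCC1(CC(=O)CC(=O)C(C)(C)C(=O)OC)OCCO1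
F7 | step 9 | methyl 4-{[4,6-bis(benzyloxy)-3-butanoyl-2,5-dimethylphenyl]methyl}-2,2-dimethyl-3,5-dioxo-6-(2-propyl-1,3-dioxolan-2-yl)hexanoate (racemic) | CCCC1(CC(=O)C(Cc2c(C)c(C(=O)CCC)c(OCc3ccccc3)c(C)c2OCc2ccccc2)C(=O)C(C)(C)C(=O)OC)OCCO1
F8 | step 8 | methyl 5-[4,6-bis(benzyloxy)-3-butanoyl-2,5-dimethylphenyl]-2,2-dimethyl-3-oxo-4-(3-propyl-1,2-oxazol-5-yl)pent-4-enoate (E/Z mixture) | CCCc1cc(C(=Cc2c(C)c(C(=O)CCC)c(OCc3ccccc3)c(C)c2OCc2ccccc2)C(=O)C(C)(C)C(=O)OC)on1
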